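Cuts (target numbering C1–C8a, side chain C1′–C5′): the senecioate ester C–O bond at C1′, the two quinone carbonyls back to a ring B 1,4-dimethyl ether, C6=C7 of ring A, then C7–C8, C4a–C5 and C2–C1′.
Enabling feature: in ring A only C6 and C7 carry hydrogen. They form a bare CH=CH unit between C5 (OMe) and C8 (OH). Two three-carbon arms on the adjacent ring B carbons C4a and C8a, one already an allylic methyl ether and the other a C8-oxygenated vinyl unit, can therefore be joined there with loss of ethene.
Forward order: ring B is bought as a benzene. Bromine enters at C2 under phenol control and the six-carbon side chain is attached at C2–C1′ by aryllithium acylation. The C4a arm comes from directed lithiation, acrolein and MeI. The C8a arm comes from unmasking the original formyl carbon and adding a vinyl Grignard reagent.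
C8 is raised to the ketone before the metathesis. Ring closure then gives a naphthalenone that tautomerises to the 5-methoxy-8-naphthol with no oxidant present. Ring A is thus formed last, followed by ester, quinone and free phenol.
Stereochemistry: the single stereocentre C1′ (S) is set by a Corey–Bakshi–Shibata reduction of the aryl ketone and is not touched again. The C5 and C8 carbinol centres are carried as mixtures and disappear on aromatisation.

Key step: step 12

Remark on the chemistry: the descriptor at C1′ in the target string is read as S, and the target locants (C1–C8a, C1′–C5′) are used for every naphthalene-stage intermediate and in all explanations.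

Step 1
Reactants: 1 2-hydroxy-5-methoxybenzaldehyde
Product: 2 3-bromo-2-hydroxy-5-methoxybenzaldehyde
Conditions: Br2, NaOAc, AcOH, rt
Reagents that add atoms: bromine, BrBr
Why: Electrophilic aromatic bromination in which the free phenol is the dominant director; its para position carries OMe and one ortho position carries CHO, so bromine should enter only at the remaining ortho carbon, the future C2.

Step 2
Reactants: 2 3-bromo-2-hydroxy-5-methoxybenzaldehyde
Product: 3 3-bromo-2,5-dimethoxybenzaldehyde
Conditions: MeI, K2CO3, DMF, rt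
Reagents that add atoms: iodomethane, CI
Why: Williamson ether synthesis on the acidic salicylaldehyde phenol, the only group in 2 that is alkylated under carbonate conditions.

Step 3
Reactants: 3 3-bromo-2,5-dimethoxybenzaldehyde
Product: 4 1-bromo-3-(dimethoxymethyl)-2,5-dimethoxybenzene
Conditions: HC(OMe)3, p-TsOH·H2O (cat.), MeOH, reflux; Et3N quench
Reagents that add atoms: trimethyl orthoformate, COC(OC)OC
Why: Acid-catalysed acetalisation with the orthoester as water scavenger; the dimethyl acetal shields the future C8 from organolithiums, later serves as a directing group, and is the most easily hydrolysed common acetal.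

Step 4
Reactants: 5 4-methylpent-3-enoic acid
Product: 7 N-methoxy-N,4-dimethylpent-3-enamide, via acylimidazole 6 (not isolated)
Conditions: 1,1'-carbonyldiimidazole, CH2Cl2, rt; then MeNHOMe·HCl, rt
Reagents that add atoms: N,O-dimethylhydroxylamine hydrochloride, CNOC.Cl
Why: Weinreb amide synthesis by acylimidazole coupling, whose near-neutral medium should keep the β,γ-alkene out of conjugation.

Step 5
Reactants: 4 1-bromo-3-(dimethoxymethyl)-2,5-dimethoxybenzene; 7 N-methoxy-N,4-dimethylpent-3-enamide
Product: 9 1-[3-(dimethoxymethyl)-2,5-dimethoxyphenyl]-4-methylpent-3-en-1-one, via aryllithium 8 (not isolated)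
Conditions: n-BuLi, THF, −78 °C; then 7, −78 → −20 °C; cold sat. aq. NH4Cl
Reagents that add atoms: none
Why: Bromine–lithium exchange followed by Weinreb ketone synthesis; the exchange outruns any deprotonation at −78 °C, the N-methoxy amide stops the addition at the ketone stage, and the cold, weakly acidic quench should leave the alkene β,γ.

Step 6
Reactants: 9 1-[3-(dimethoxymethyl)-2,5-dimethoxyphenyl]-4-methylpent-3-en-1-one
Product: 10 (1S)-1-[3-(dimethoxymethyl)-2,5-dimethoxyphenyl]-4-methylpent-3-en-1-ol
Conditions: (R)-2-methyl-CBS-oxazaborolidine [(3aR)-1-methyl-3,3-diphenyltetrahydro-1H,3H-pyrrolo[1,2-c][1,3,2]oxazaborole, 10 mol %], BH3·SMe2, THF, −20 °C, slow addition of 9; MeOH quench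
Reagents that add atoms: none
Why: Corey–Bakshi–Shibata reduction in which the (R)-catalyst places the aryl group as the large substituent and delivers hydride to the Re face, which should give the S carbinol; the catalysed carbonyl reduction is much faster than hydroboration of the trisubstituted alkene.

Step 7
Reactants: 10 (1S)-1-[3-(dimethoxymethyl)-2,5-dimethoxyphenyl]-4-methylpent-3-en-1-ol
Product: 11 (1S)-1-(tert-butyldimethylsilyloxy)-1-[3-(dimethoxymethyl)-2,5-dimethoxyphenyl]-4-methylpent-3-ene
Conditions: TBSCl, imidazole, DMF, rt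
Reagents that add atoms: tert-butyldimethylsilyl chloride, CC(C)(C)[Si](C)(C)Cl
Why: Imidazole-promoted O-silylation, which keeps the C1′–O bond and hence the configuration; the chloride is chosen over the triflate because silyl triflates activate dimethyl acetals.

Step 8
Reactants: 11 (1S)-1-(tert-butyldimethylsilyloxy)-1-[3-(dimethoxymethyl)-2,5-dimethoxyphenyl]-4-methylpent-3-ene; 12 acrolein (prop-2-enal)
Product: 15 (1S)-1-(tert-butyldimethylsilyloxy)-1-[3-(dimethoxymethyl)-2,5-dimethoxy-4-(1-methoxyprop-2-en-1-yl)phenyl]-4-methylpent-3-ene (both epimers at C5), via C4a-aryllithium 13 (not isolated), via lithium alkoxide 14 (not isolated)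
Conditions: n-BuLi (1.3 equiv), Et2O, 0 °C; 12, −78 °C; then MeI, DMPU, −78 °C → rt
Reagents that add atoms: iodomethane, CI
Why: Directed ortho-metalation, 1,2-addition and Williamson methylation in one flask: C4a–H is the only ring hydrogen flanked by two coordinating groups (the C4 methoxy group and the acetal on C8a) while C3–H is screened by the bulky, poorly coordinating silyl ether, the aryllithium adds to the carbonyl carbon of acrolein, and methylating the alkoxide before any work-up avoids a free hydroxy acetal that would close to a cyclic acetal with trace acid; the new ether centre forms unselectively and is lost later.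

Step 9
Reactants: 15 (1S)-1-(tert-butyldimethylsilyloxy)-1-[3-(dimethoxymethyl)-2,5-dimethoxy-4-(1-methoxyprop-2-en-1-yl)phenyl]-4-methylpent-3-ene
Product: 16 3-[(1S)-1-(tert-butyldimethylsilyloxy)-4-methylpent-3-en-1-yl]-2,5-dimethoxy-6-(1-methoxyprop-2-en-1-yl)benzaldehyde
Conditions: pyridinium p-toluenesulfonate (cat.), acetone/H2O, rt
Reagents that add atoms: water, O
Why: Acid-catalysed acetal hydrolysis; the aryl dimethyl acetal ionises far faster than the benzylic silyl ether or the allylic methyl ether, so the weak pyridinium acid in wet acetone should free only the C8 aldehyde.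

Step 10
Reactants: 16 3-[(1S)-1-(tert-butyldimethylsilyloxy)-4-methylpent-3-en-1-yl]-2,5-dimethoxy-6-(1-methoxyprop-2-en-1-yl)benzaldehyde; 17 vinylmagnesium bromide
Product: 18 1-{3-[(1S)-1-(tert-butyldimethylsilyloxy)-4-methylpent-3-en-1-yl]-2,5-dimethoxy-6-(1-methoxyprop-2-en-1-yl)phenyl}prop-2-en-1-ol (diastereomer mixture at C5 and C8)
Conditions: 17, THF, −78 → 0 °C; sat. aq. NH4Cl
Reagents that add atoms: none
Why: Grignard 1,2-addition gives the second arm directly as the free carbinol, so the C5–OMe/C8–O pattern follows from the order in which the arms were built; no facial control is needed because C8 becomes sp2 in the next step.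

Step 11
Reactants: 18 1-{3-[(1S)-1-(tert-butyldimethylsilyloxy)-4-methylpent-3-en-1-yl]-2,5-dimethoxy-6-(1-methoxyprop-2-en-1-yl)phenyl}prop-2-en-1-ol
Product: 19 1-{3-[(1S)-1-(tert-butyldimethylsilyloxy)-4-methylpent-3-en-1-yl]-2,5-dimethoxy-6-(1-methoxyprop-2-en-1-yl)phenyl}prop-2-en-1-one (both epimers at C5)
Conditions: activated MnO2, CH2Cl2, rt; filtration through Celite, used without delay
Reagents that add atoms: none
Why: MnO2 oxidation of an alcohol that is both allylic and benzylic; the neutral heterogeneous medium should spare the acid-sensitive allylic ether, the silyl ether and the isolated alkenes, and the aryl vinyl ketone cannot be oxidised further.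

Step 12
Reactants: 19 1-{3-[(1S)-1-(tert-butyldimethylsilyloxy)-4-methylpent-3-en-1-yl]-2,5-dimethoxy-6-(1-methoxyprop-2-en-1-yl)phenyl}prop-2-en-1-one
Product: 22 2-[(1S)-1-(tert-butyldimethylsilyloxy)-4-methylpent-3-en-1-yl]-1,4,5-trimethoxynaphthalen-8-yl acetate, via naphthalenone 20 (not isolated), via naphthol 21 (not isolated)
Conditions: RuCl2(=CHPh)(H2IMes)(PCy3) (second-generation Grubbs catalyst, 5 mol %), CH2Cl2 (5 mM), 40 °C, argon; then Et3N, Ac2O, 4-(dimethylamino)pyridine (DMAP, cat.), rt
Reagents that add atoms: acetic anhydride, CC(=O)OC(C)=O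
Why: After loss of PCy3 the ruthenium benzylidene exchanges with the terminal alkene of the more electron-rich 1-methoxyallyl arm, the new alkylidene adds to the neighbouring acryloyl C=C in a [2+2] step, and cycloreversion of the ruthenacyclobutane forms C6=C7 together with a ruthenium methylidene that carries the chain while ethene escapes. The closest known reaction type is ring-closing metathesis of 1-(2-allylaryl)prop-2-en-1-ones and of acyclic 1,4,7-trien-3-ones, followed by keto–enol tautomerisation to naphthols or phenols. Ring A closes as a six-membered carbocycle by union of two terminal vinyl groups whose anchor carbons C4a and C8a are ortho neighbours on ring B, so the new alkene can only be cis and the closure costs little entropy. No stereocentre is formed: C5 of 20 gives up its hydrogen in the aromatisation-driven tautomerisation to 21, which Et3N completes, and C1′ lies outside the reacting array. The step needs chemoselectivity for the two monosubstituted alkenes over the trisubstituted C3′=C4′ alkene, which is secured by the much slower metathesis of the latter and by the fact that it could only close an eight-membered ring. Because C8 is already a ketone, no oxidant meets the electron-rich naphthol and no water or methanol can be lost from a dihydronaphthalene, and acetylation in the same flask shields 21 from air.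

Step 13
Reactants: 22 2-[(1S)-1-(tert-butyldimethylsilyloxy)-4-methylpent-3-en-1-yl]-1,4,5-trimethoxynaphthalen-8-yl acetate
Product: 23 2-[(1S)-1-hydroxy-4-methylpent-3-en-1-yl]-1,4,5-trimethoxynaphthalen-8-yl acetate
Conditions: HF·pyridine, pyridine, THF, 0 °C → rt
Reagents that add atoms: none
Why: Fluoride-induced silyl ether cleavage in a pyridine-buffered medium, chosen because basic fluoride sources would also remove the aryl acetate; the C1′–O bond is not broken, so the configuration is kept.

Step 14
Reactants: 23 2-[(1S)-1-hydroxy-4-methylpent-3-en-1-yl]-1,4,5-trimethoxynaphthalen-8-yl acetate; 24 3-methylbut-2-enoic acid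
Product: 26 (1S)-1-(8-acetoxy-1,4,5-trimethoxynaphthalen-2-yl)-4-methylpent-3-en-1-yl 3-methylbut-2-enoate, via O-acylisourea 25 (not isolated)
Conditions: N,N'-dicyclohexylcarbodiimide (DCC), DMAP (cat.), CH2Cl2, 0 °C → rt
Reagents that add atoms: none
Why: Steglich esterification, an O-acylation with retention at C1′; carbodiimide activation avoids the vinylketene pathway by which the acid chloride and amine bases deconjugate the senecioyl group.

Step 15
Reactants: 26 (1S)-1-(8-acetoxy-1,4,5-trimethoxynaphthalen-2-yl)-4-methylpent-3-en-1-yl 3-methylbut-2-enoate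
Product: 27 (1S)-1-(8-acetoxy-5-methoxy-1,4-dioxo-1,4-dihydronaphthalen-2-yl)-4-methylpent-3-en-1-yl 3-methylbut-2-enoate
Conditions: (NH4)2Ce(NO3)6 (2.5 equiv), MeCN/H2O, 0 °C
Reagents that add atoms: water, O
Why: Oxidative demethylation of a hydroquinone dimethyl ether by tetravalent cerium, with two one-electron oxidations and attack of water at C1 and C4 releasing methanol; ring B reacts because it carries the para-dimethoxy pair and an alkyl donor, whereas ring A is deactivated by the acetate and has only one cleavable ether.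

Step 16
Reactants: 27 (1S)-1-(8-acetoxy-5-methoxy-1,4-dioxo-1,4-dihydronaphthalen-2-yl)-4-methylpent-3-en-1-yl 3-methylbut-2-enoate
Product: 28 (1S)-1-(8-hydroxy-5-methoxy-1,4-dioxo-1,4-dihydronaphthalen-2-yl)-4-methylpent-3-en-1-yl 3-methylbut-2-enoate
Conditions: K2CO3 (1.0 equiv), MeOH/CH2Cl2, 0 °C, short contact; sat. aq. NH4Cl
Reagents that add atoms: none
Why: Base-mediated methanolysis (transesterification); the acetate of an electron-poor peri-quinone phenol is an activated aryl ester and should exchange far faster than the hindered, conjugated ester of a secondary alcohol, and the phenoxide formed lowers the electrophilicity of the quinone until the quench.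

Compound list
1 | 2-hydroxy-5-methoxybenzaldehyde | COc1ccc(O)c(C=O)c1 | starting material
2 | 3-bromo-2-hydroxy-5-methoxybenzaldehyde | COc1cc(Br)c(O)c(C=O)c1 | intermediate
3 | 3-bromo-2,5-dimethoxybenzaldehyde | COc1cc(Br)c(OC)c(C=O)c1 | intermediate
4 | 1-bromo-3-(dimethoxymethyl)-2,5-dimethoxybenzene | COc1cc(Br)c(OC)c(C(OC)OC)c1 | intermediate
5 | 4-methylpent-3-enoic acid | CC(C)=CCC(=O)O | starting material
6 | 1-(imidazol-1-yl)-4-methylpent-3-en-1-one (acylimidazole, not isolated) | CC(C)=CCC(=O)n1ccnc1 | intermediate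
7 | N-methoxy-N,4-dimethylpent-3-enamide | CC(C)=CCC(=O)N(C)OC | intermediate
8 | [3-(dimethoxymethyl)-2,5-dimethoxyphenyl]lithium (not isolated) | COc1cc([Li])c(OC)c(C(OC)OC)c1 | intermediate
9 | 1-[3-(dimethoxymethyl)-2,5-dimethoxyphenyl]-4-methylpent-3-en-1-one | COc1cc(C(=O)CC=C(C)C)c(OC)c(C(OC)OC)c1 | intermediate
10 | (1S)-1-[3-(dimethoxymethyl)-2,5-dimethoxyphenyl]-4-methylpent-3-en-1-ol | COc1cc([C@H](CC=C(C)C)O)c(OC)c(C(OC)OC)c1 | intermediate
11 | (1S)-1-(tert-butyldimethylsilyloxy)-1-[3-(dimethoxymethyl)-2,5-dimethoxyphenyl]-4-methylpent-3-ene | COc1cc([C@H](CC=C(C)C)O[Si](C)(C)C(C)(C)C)c(OC)c(C(OC)OC)c1 | intermediate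
12 | acrolein (prop-2-enal) | C=CC=O | starting material
13 | {4-[(1S)-1-(tert-butyldimethylsilyloxy)-4-methylpent-3-en-1-yl]-2-(dimethoxymethyl)-3,6-dimethoxyphenyl}lithium (not isolated) | COc1cc([C@H](CC=C(C)C)O[Si](C)(C)C(C)(C)C)c(OC)c(C(OC)OC)c1[Li] | intermediate
14 | lithium 1-{4-[(1S)-1-(tert-butyldimethylsilyloxy)-4-methylpent-3-en-1-yl]-2-(dimethoxymethyl)-3,6-dimethoxyphenyl}prop-2-en-1-olate (not isolated) | COc1cc([C@H](CC=C(C)C)O[Si](C)(C)C(C)(C)C)c(OC)c(C(OC)OC)c1C(O[Li])C=C | intermediate
15 | (1S)-1-(tert-butyldimethylsilyloxy)-1-[3-(dimethoxymethyl)-2,5-dimethoxy-4-(1-methoxyprop-2-en-1-yl)phenyl]-4-methylpent-3-ene, epimers at C5 | COc1cc([C@H](CC=C(C)C)O[Si](C)(C)C(C)(C)C)c(OC)c(C(OC)OC)c1C(OC)C=C | intermediate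
16 | 3-[(1S)-1-(tert-butyldimethylsilyloxy)-4-methylpent-3-en-1-yl]-2,5-dimethoxy-6-(1-methoxyprop-2-en-1-yl)benzaldehyde | COc1cc([C@H](CC=C(C)C)O[Si](C)(C)C(C)(C)C)c(OC)c(C=O)c1C(OC)C=C | intermediate
17 | vinylmagnesium bromide | C=C[Mg]Br | starting material
18 | 1-{3-[(1S)-1-(tert-butyldimethylsilyloxy)-4-methylpent-3-en-1-yl]-2,5-dimethoxy-6-(1-methoxyprop-2-en-1-yl)phenyl}prop-2-en-1-ol, mixture at C5 and C8 | COc1cc([C@H](CC=C(C)C)O[Si](C)(C)C(C)(C)C)c(OC)c(C(O)C=C)c1C(OC)C=C | intermediate
19 | 1-{3-[(1S)-1-(tert-butyldimethylsilyloxy)-4-methylpent-3-en-1-yl]-2,5-dimethoxy-6-(1-methoxyprop-2-en-1-yl)phenyl}prop-2-en-1-one (metathesis precursor) | COc1cc([C@H](CC=C(C)C)O[Si](C)(C)C(C)(C)C)c(OC)c(C(=O)C=C)c1C(OC)C=C | intermediate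
20 | 2-[(1S)-1-(tert-butyldimethylsilyloxy)-4-methylpent-3-en-1-yl]-1,4,5-trimethoxy-5H-naphthalen-8-one (metathesis product, not isolated) | COc1cc([C@H](CC=C(C)C)O[Si](C)(C)C(C)(C)C)c(OC)c2c1C(OC)C=CC2=O | intermediate
21 | 2-[(1S)-1-(tert-butyldimethylsilyloxy)-4-methylpent-3-en-1-yl]-1,4,5-trimethoxynaphthalen-8-ol (not isolated) | COc1cc([C@H](CC=C(C)C)O[Si](C)(C)C(C)(C)C)c(OC)c2c(O)ccc(OC)c12 | intermediate
22 | 2-[(1S)-1-(tert-butyldimethylsilyloxy)-4-methylpent-3-en-1-yl]-1,4,5-trimethoxynaphthalen-8-yl acetate | COc1cc([C@H](CC=C(C)C)O[Si](C)(C)C(C)(C)C)c(OC)c2c(OC(C)=O)ccc(OC)c12 | intermediate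
23 | 2-[(1S)-1-hydroxy-4-methylpent-3-en-1-yl]-1,4,5-trimethoxynaphthalen-8-yl acetate | COc1cc([C@H](CC=C(C)C)O)c(OC)c2c(OC(C)=O)ccc(OC)c12 | intermediate
24 | 3-methylbut-2-enoic acid (senecioic acid) | CC(C)=CC(=O)O | starting material
25 | N,N'-dicyclohexyl-O-(3-methylbut-2-enoyl)isourea (not isolated) | CC(C)=CC(=O)OC(=NC1CCCCC1)NC1CCCCC1 | intermediate
26 | (1S)-1-(8-acetoxy-1,4,5-trimethoxynaphthalen-2-yl)-4-methylpent-3-en-1-yl 3-methylbut-2-enoate | COc1cc([C@H](CC=C(C)C)OC(=O)C=C(C)C)c(OC)c2c(OC(C)=O)ccc(OC)c12 | intermediate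
27 | (1S)-1-(8-acetoxy-5-methoxy-1,4-dioxo-1,4-dihydronaphthalen-2-yl)-4-methylpent-3-en-1-yl 3-methylbut-2-enoate | COc1ccc(OC(C)=O)c2c1C(=O)C=C([C@H](CC=C(C)C)OC(=O)C=C(C)C)C2=O | intermediate
28 | (1S)-1-(8-hydroxy-5-methoxy-1,4-dioxo-1,4-dihydronaphthalen-2-yl)-4-methylpent-3-en-1-yl 3-methylbut-2-enoate (CNP0299347.1) | COc1ccc(O)c2c1C(=O)C=C([C@H](CC=C(C)C)OC(=O)C=C(C)C)C2=O | target

Total step count: 16. Longest linear sequence: 15 (steps 1–3 and 5–16; step 4 is the side branch).

Steps most likely to fail

Step 8. Butyllithium may remove the wrong proton: C3–H, or the benzylic C1′–H next to the silyl ether. The latter would be followed by silyl migration from oxygen to carbon and erosion of configuration. Acrolein may also polymerise on the hindered aryllithium.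

Fallback: the deprotonation is moved to the very start, before bromine, alkene and stereocentre exist, and C2 is halogenated afterwards.
- Setting out from 1, O-methylation (MeI, K2CO3) gives 2,5-dimethoxybenzaldehyde F1, and acetalisation as in step 3 gives 2-(dimethoxymethyl)-1,4-dimethoxybenzene F2.
- n-BuLi in Et2O followed by DMF formylates the carbon between acetal and methoxy group, giving 2-(dimethoxymethyl)-3,6-dimethoxybenzaldehyde F3.
- N-bromosuccinimide in DMF should brominate para to the free formyl group and ortho to the methoxy group that is not conjugated with it, the orientation known for 2,5-dimethoxybenzaldehyde. This gives 4-bromo-2-(dimethoxymethyl)-3,6-dimethoxybenzaldehyde F4.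
- Addition of 17 gives 1-[4-bromo-2-(dimethoxymethyl)-3,6-dimethoxyphenyl]prop-2-en-1-ol F5, which is methylated crude with NaH and MeI to 1-bromo-3-(dimethoxymethyl)-2,5-dimethoxy-4-(1-methoxyprop-2-en-1-yl)benzene F6.
- Bromine–lithium exchange at −78 °C and acylation with 7 give 1-[3-(dimethoxymethyl)-2,5-dimethoxy-4-(1-methoxyprop-2-en-1-yl)phenyl]-4-methylpent-3-en-1-one F7.
- Reduction with the (R)-oxazaborolidine and catecholborane, which spares the terminal alkene, gives (1S)-1-[3-(dimethoxymethyl)-2,5-dimethoxy-4-(1-methoxyprop-2-en-1-yl)phenyl]-4-methylpent-3-en-1-ol F8.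
- Silylation as in step 7 returns to the route at 15.

Step 12. The twisted, electron-poor aryl vinyl ketone may be consumed by oligomerisation or intermolecular metathesis before the alkylidene, which must form on a hindered allylic ether, closes the ring.

Fallback: the ring is closed one oxidation level lower and oxidised afterwards.
- Setting out from 18, the free carbinol, whose allylic hydroxyl group speeds up catalyst loading, is cyclised with the same ruthenium catalyst in acid-free CH2Cl2. This gives 2-[(1S)-1-(tert-butyldimethylsilyloxy)-4-methylpent-3-en-1-yl]-1,4,5-trimethoxy-5,8-dihydronaphthalen-8-ol F9.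
- A brief treatment with MnO2 then oxidises C8 and comes back to the route at 20.
- The suspension is filtered directly into Et3N, Ac2O and DMAP, so that the naphthol is acetylated as soon as it forms and 22 is reached.

Step 16. Methanolysis may not stay selective. The side-chain ester may be lost by exchange or elimination, or methoxide may add at C3 of the quinone.

Fallback: the senecioate is introduced last, so that no second ester is present when the acetate is removed.
- Setting out from 22, oxidation with (NH4)2Ce(NO3)6 as in step 15 gives 2-[(1S)-1-(tert-butyldimethylsilyloxy)-4-methylpent-3-en-1-yl]-5-methoxy-1,4-dioxo-1,4-dihydronaphthalen-8-yl acetate F10.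
- K2CO3 in MeOH gives 2-[(1S)-1-(tert-butyldimethylsilyloxy)-4-methylpent-3-en-1-yl]-8-hydroxy-5-methoxynaphthalene-1,4-dione F11.
- HF·pyridine gives 8-hydroxy-2-[(1S)-1-hydroxy-4-methylpent-3-en-1-yl]-5-methoxynaphthalene-1,4-dione F12.
- Steglich esterification with 24 should acylate only the side-chain hydroxyl, because the peri phenol is tied up in a hydrogen bond to the C1 carbonyl. This arrives at 28.

Further compounds
F1 | step 8 | 2,5-dimethoxybenzaldehyde | COc1ccc(OC)c(C=O)c1
F2 | step 8 | 2-(dimethoxymethyl)-1,4-dimethoxybenzene | COc1ccc(OC)c(C(OC)OC)c1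
F3 | step 8 | 2-(dimethoxymethyl)-3,6-dimethoxybenzaldehyde | COc1ccc(OC)c(C(OC)OC)c1C=O
F4 | step 8 | 4-bromo-2-(dimethoxymethyl)-3,6-dimethoxybenzaldehyde | COc1cc(Br)c(OC)c(C(OC)OC)c1C=O
F5 | step 8 | 1-[4-bromo-2-(dimethoxymethyl)-3,6-dimethoxyphenyl]prop-2-en-1-ol | COc1cc(Br)c(OC)c(C(OC)OC)c1C(O)C=C
F6 | step 8 | 1-bromo-3-(dimethoxymethyl)-2,5-dimethoxy-4-(1-methoxyprop-2-en-1-yl)benzene | COc1cc(Br)c(OC)c(C(OC)OC)c1C(OC)C=C
F7 | step 8 | 1-[3-(dimethoxymethyl)-2,5-dimethoxy-4-(1-methoxyprop-2-en-1-yl)phenyl]-4-methylpent-3-en-1-one | COc1cc(C(=O)CC=C(C)C)c(OC)c(C(OC)OC)c1C(OC)C=C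
F8 | step 8 | (1S)-1-[3-(dimethoxymethyl)-2,5-dimethoxy-4-(1-methoxyprop-2-en-1-yl)phenyl]-4-methylpent-3-en-1-ol | COc1cc([C@H](CC=C(C)C)O)c(OC)c(C(OC)OC)c1C(OC)C=C
F9 | step 12 | 2-[(1S)-1-(tert-butyldimethylsilyloxy)-4-methylpent-3-en-1-yl]-1,4,5-trimethoxy-5,8-dihydronaphthalen-8-ol | COc1cc([C@H](CC=C(C)C)O[Si](C)(C)C(C)(C)C)c(OC)c2c1C(OC)C=CC2O
F10 | step 16 | 2-[(1S)-1-(tert-butyldimethylsilyloxy)-4-methylpent-3-en-1-yl]-5-methoxy-1,4-dioxo-1,4-dihydronaphthalen-8-yl acetate | COc1ccc(OC(C)=O)c2c1C(=O)C=C([C@H](CC=C(C)C)O[Si](C)(C)C(C)(C)C)C2=O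
F11 | step 16 | 2-[(1S)-1-(tert-butyldimethylsilyloxy)-4-methylpent-3-en-1-yl]-8-hydroxy-5-methoxynaphthalene-1,4-dione | COc1ccc(O)c2c1C(=O)C=C([C@H](CC=C(C)C)O[Si](C)(C)C(C)(C)C)C2=O
F12 | step 16 | 8-hydroxy-2-[(1S)-1-hydroxy-4-methylpent-3-en-1-yl]-5-methoxynaphthalene-1,4-dione | COc1ccc(O)c2c1C(=O)C=C([C@H](CC=C(C)C)O)C2=O
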